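## Plan

1. Retrosynthetic cuts, in order: the C1'=C2' bond of the side chain (cross-metathesis, then saturation); the ring bond C4a–C5; the alkene of the allylic carbonate tether (cross-metathesis); the O4–methyl bond, paired with N–O–methyl formation; the C8 O–methyl bond; the C8a–C8 bond to the heterocycle.
2. Enabling feature: C4a is the α-carbon of the vinylogous hydroxamate N1–C8a=C4a–C4=O of the pyridone ring and its only free nucleophilic carbon. The C5 stereocentre is bonded directly to it, so an allyl electrophile tethered from C8a can close the carbocycle C4a–C5–C6–C7–C8–C8a there.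
3. Forward: the pyridine ring is bought as its N-oxide and acylated at its free α-position (later C8a). The ketone becomes the C8 methyl ether, the N-oxide becomes the 1-methoxy-4-pyridone, and the tether is extended to an allylic carbonate.
4. The carbocycle, the only ring made, then closes, and the resulting vinyl group is grown into the 5-phenylpentyl chain.
5. Stereochemistry: C8 (R) comes from catalyst-controlled transfer hydrogenation of the aryl ketone. C5 comes from the chiral phosphoramidite on iridium in the ring closure (5R as the vinyl compound, named 5S in the target after chain extension, same geometry, cis to the C8 methoxy group).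

Key step: step 7

Remark: the facial sense assigned to the (Sa,Sc,Sc) phosphoramidite in step 7 follows the usual outer-sphere model for alkyl-substituted allyl carbonates; if the substrate follows the opposite sense, the mirror-image ligand is used and nothing else changes.

## Route

Step 1
Reactants: 1 pent-4-enoic acid
Product: 3 N-methoxy-N-methylpent-4-enamide, via acyl imidazole 2 (not isolated)
Conditions: CDI (1.1 equiv), CH2Cl2, 0 °C to rt; then MeNH(OMe)·HCl (1.2 equiv), rt
Reagents that add atoms: N,O-dimethylhydroxylamine hydrochloride, CNOC.Cl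
Why: Weinreb amide formation through the acyl imidazole is a standard amine acylation that leaves the remote terminal alkene untouched.

Step 2
Reactants: 4 3,4-dimethoxy-2-methylpyridine 1-oxide; 3 N-methoxy-N-methylpent-4-enamide
Product: 7 1-(4,5-dimethoxy-6-methyl-1-oxidopyridin-1-ium-2-yl)pent-4-en-1-one, via pyridylmagnesium chloride 5 (not isolated), via tetrahedral magnesium adduct 6 (not isolated)
Conditions: i-PrMgCl (1.2 equiv), THF, −78 °C, 1 h; then 3 (1.3 equiv), −78 to −20 °C; aq. NH4Cl
Reagents that add atoms: none
Why: Directed α-magnesiation of a pyridine N-oxide (the N-oxide oxygen steers the base to C6, the only free α-position) followed by Weinreb ketone synthesis, in which the chelated adduct 6 should prevent over-addition.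

Step 3
Reactants: 7 1-(4,5-dimethoxy-6-methyl-1-oxidopyridin-1-ium-2-yl)pent-4-en-1-one
Product: 8 (1R)-1-(4,5-dimethoxy-6-methyl-1-oxidopyridin-1-ium-2-yl)pent-4-en-1-ol
Conditions: RuCl(p-cymene)[(R,R)-TsDPEN] (1 mol %), HCO2H/Et3N (5:2), CH2Cl2, rt
Reagents that add atoms: none
Why: Noyori asymmetric transfer hydrogenation of an aryl alkyl ketone, in which the (R,R) catalyst should deliver hydride to the face giving the (R) carbinol by the usual aryl/arene-ligand model, while the outer-sphere mechanism leaves the N-oxide and the isolated alkene alone.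

Step 4
Reactants: 8 (1R)-1-(4,5-dimethoxy-6-methyl-1-oxidopyridin-1-ium-2-yl)pent-4-en-1-ol
Product: 9 3,4-dimethoxy-6-[(1R)-1-methoxypent-4-en-1-yl]-2-methylpyridine 1-oxide
Conditions: NaH (1.2 equiv), THF, 0 °C; MeI (1.5 equiv), 0 °C to rt
Reagents that add atoms: iodomethane, CI
Why: Williamson ether synthesis, in which alkoxide methylation is far faster than attack of the N-oxide oxygen on MeI at this temperature and the carbinol C–H is not acidic enough for NaH, so the C8 configuration is kept.

Step 5
Reactants: 9 3,4-dimethoxy-6-[(1R)-1-methoxypent-4-en-1-yl]-2-methylpyridine 1-oxide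
Product: 11 1,5-dimethoxy-2-[(1R)-1-methoxypent-4-en-1-yl]-6-methylpyridin-4(1H)-one, via dimethoxypyridinium triflate 10 (not isolated)
Conditions: MeOTf (1.05 equiv), CH2Cl2, 0 °C to rt; solvent switch; NaI (1.5 equiv), MeCN, 60 °C, sealed tube, dark
Reagents that add atoms: methyl trifluoromethanesulfonate, COS(=O)(=O)C(F)(F)F
Why: O-methylation of the N-oxide followed by iodide SN2 cleavage of the O4 methyl (the classical 4-alkoxypyridinium to 4-pyridone dealkylation, overall the alkoxypyridine N-oxide to N-alkoxypyridone rearrangement), where cleavage at the N–O methyl only returns 9 for re-alkylation by the MeI formed, so the material should drain to the vinylogous hydroxamate 11 without base and without touching C8.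

Step 6
Reactants: 11 1,5-dimethoxy-2-[(1R)-1-methoxypent-4-en-1-yl]-6-methylpyridin-4(1H)-one; 12 allyl methyl carbonate
Product: 13 methyl (2E,6R)-6-(1,5-dimethoxy-6-methyl-4-oxo-1,4-dihydropyridin-2-yl)-6-methoxyhex-2-en-1-yl carbonate
Conditions: second-generation Grubbs catalyst RuCl2(=CHPh)(H2IMes)(PCy3) (5 mol %), 12 (4 equiv), CH2Cl2, 40 °C; any Z isomer removed on AgNO3-impregnated silica
Reagents that add atoms: none
Why: Olefin cross-metathesis of an unhindered terminal alkene with an excess of an allylic carbonate is a standard, thermodynamically E-selective entry to substrates for iridium allylation, and the pyridone is placed after the N-oxide stage so that no N-oxide meets the ruthenium carbene.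

Step 7
Reactants: 13 methyl (2E,6R)-6-(1,5-dimethoxy-6-methyl-4-oxo-1,4-dihydropyridin-2-yl)-6-methoxyhex-2-en-1-yl carbonate
Product: 14 (5R,8R)-5-ethenyl-1,3,8-trimethoxy-2-methyl-5,6,7,8-tetrahydroquinolin-4(1H)-one
Conditions: [Ir(cod)Cl]2 (2.5 mol %), (Sa,Sc,Sc)-O,O'-(1,1'-binaphthyl-2,2'-diyl)-N,N-bis(1-phenylethyl)phosphoramidite (5 mol %), pre-activated with n-PrNH2 (THF, 50 °C, then volatiles removed); 13, DBU (0.2 equiv), THF (0.05 M), 50 °C
Reagents that add atoms: none
Why: Proposed new method: the cyclometalated monovalent iridium–phosphoramidite complex ionises the allylic carbonate of 13 (loss of CO2 and methoxide) to a trivalent π-allyliridium, C4a of the vinylogous hydroxamate attacks the substituted allyl terminus on the face away from the metal, and methoxide or DBU removes the C4a proton of the cationic σ-adduct so that the pyridone is restored. The closest known reaction type is the iridium-catalysed intramolecular asymmetric allylic Friedel–Crafts alkylation of indoles, pyrroles and phenols with [Ir(cod)Cl]2 and a chiral phosphoramidite; a 4-pyridone carbon has not been used in that role, but this position is where 4-pyridones take up electrophiles such as halogens, and the tether makes the attack intramolecular. The carbocycle C4a–C5–C6–C7–C8–C8a closes in the 6-exo mode with respect to the allyl unit, which leaves the other two allyl carbons outside the ring as the vinyl group. C5 is set by the phosphoramidite, which decides the allyl face that iridium binds and so the face the ring carbon attacks, independently of C8; the (Sa,Sc,Sc) ligand is expected to give 5R, cis to the C8 methoxy group. The step needs branched over linear attack, C- over O-alkylation and cis over trans closure: iridium directs nucleophiles to the substituted terminus and linear closure would demand an eight-membered ring holding an E alkene, N1 and C3 are blocked by methoxy groups, O4 cannot reach the allyl unit without an eight-membered bridged ring, and the cis/trans outcome is under ligand control. Intermolecular O4-allylation, if it occurs, gives an allyloxypyridinium that the catalyst can ionise again, so it should be reversible.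

Step 8
Reactants: 14 (5R,8R)-5-ethenyl-1,3,8-trimethoxy-2-methyl-5,6,7,8-tetrahydroquinolin-4(1H)-one; 15 5-phenyl-1-pentene
Product: 16 (5R,8R)-1,3,8-trimethoxy-2-methyl-5-[(1E)-5-phenylpent-1-en-1-yl]-5,6,7,8-tetrahydroquinolin-4(1H)-one
Conditions: second-generation Grubbs catalyst RuCl2(=CHPh)(H2IMes)(PCy3) (5–10 mol %), 15 (4 equiv), 1,4-benzoquinone (10 mol %), CH2Cl2, 40 °C
Reagents that add atoms: none
Why: Olefin cross-metathesis of an α-branched vinyl group with an excess of an unhindered terminal alkene is well precedented, and benzoquinone is added to suppress ruthenium hydride alkene migration that would endanger C5.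

Step 9
Reactants: 16 (5R,8R)-1,3,8-trimethoxy-2-methyl-5-[(1E)-5-phenylpent-1-en-1-yl]-5,6,7,8-tetrahydroquinolin-4(1H)-one
Product: 17 waltherione H, (5S,8R)-1,3,8-trimethoxy-2-methyl-5-(5-phenylpentyl)-5,6,7,8-tetrahydroquinolin-4(1H)-one
Conditions: H2 (1 atm), RhCl(PPh3)3 (10 mol %), PhH/EtOH (1:1), rt
Reagents that add atoms: none
Why: Homogeneous hydrogenation with RhCl(PPh3)3 should saturate the unhindered disubstituted alkene without hydrogenolysis of the N–OMe bond or reduction of the pyridone or phenyl ring, and it does not touch C5 or C8 (the descriptor at C5 changes to S only through the priority rules).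

## Compound list

1 | pent-4-enoic acid | C=CCCC(=O)O | starting material
2 | 1-(1H-imidazol-1-yl)pent-4-en-1-one | C=CCCC(=O)n1ccnc1 | intermediate
3 | N-methoxy-N-methylpent-4-enamide | C=CCCC(=O)N(C)OC | intermediate
4 | 3,4-dimethoxy-2-methylpyridine 1-oxide | COc1cc[n+]([O-])c(C)c1OC | starting material
5 | chlorido(4,5-dimethoxy-6-methyl-1-oxidopyridin-1-ium-2-yl)magnesium | COc1cc([Mg]Cl)[n+]([O-])c(C)c1OC | intermediate
6 | chloromagnesium 1-(4,5-dimethoxy-6-methyl-1-oxidopyridin-1-ium-2-yl)-1-[methoxy(methyl)amino]pent-4-en-1-olate | COc1cc(C(CCC=C)(O[Mg]Cl)N(C)OC)[n+]([O-])c(C)c1OC | intermediate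
7 | 1-(4,5-dimethoxy-6-methyl-1-oxidopyridin-1-ium-2-yl)pent-4-en-1-one | COc1cc(C(=O)CCC=C)[n+]([O-])c(C)c1OC | intermediate
8 | (1R)-1-(4,5-dimethoxy-6-methyl-1-oxidopyridin-1-ium-2-yl)pent-4-en-1-ol | COc1cc([C@H](O)CCC=C)[n+]([O-])c(C)c1OC | intermediate
9 | 3,4-dimethoxy-6-[(1R)-1-methoxypent-4-en-1-yl]-2-methylpyridine 1-oxide | COc1cc([C@H](OC)CCC=C)[n+]([O-])c(C)c1OC | intermediate
10 | 1,3,4-trimethoxy-6-[(1R)-1-methoxypent-4-en-1-yl]-2-methylpyridin-1-ium trifluoromethanesulfonate | COc1cc([C@H](OC)CCC=C)[n+](OC)c(C)c1OC.[O-]S(=O)(=O)C(F)(F)F | intermediate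
11 | 1,5-dimethoxy-2-[(1R)-1-methoxypent-4-en-1-yl]-6-methylpyridin-4(1H)-one | COc1c(C)n(OC)c(cc1=O)[C@H](OC)CCC=C | intermediate
12 | allyl methyl carbonate | C=CCOC(=O)OC | starting material
13 | methyl (2E,6R)-6-(1,5-dimethoxy-6-methyl-4-oxo-1,4-dihydropyridin-2-yl)-6-methoxyhex-2-en-1-yl carbonate | COc1c(C)n(OC)c(cc1=O)[C@H](OC)CC/C=C/COC(=O)OC | intermediate
14 | (5R,8R)-5-ethenyl-1,3,8-trimethoxy-2-methyl-5,6,7,8-tetrahydroquinolin-4(1H)-one | COc1c(C)n(OC)c2c(c1=O)[C@@H](C=C)CC[C@H]2OC | intermediate
15 | 5-phenyl-1-pentene | C=CCCCc1ccccc1 | starting material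
16 | (5R,8R)-1,3,8-trimethoxy-2-methyl-5-[(1E)-5-phenylpent-1-en-1-yl]-5,6,7,8-tetrahydroquinolin-4(1H)-one | COc1c(C)n(OC)c2c(c1=O)[C@@H](/C=C/CCCc1ccccc1)CC[C@H]2OC | intermediate
17 | waltherione H, (5S,8R)-1,3,8-trimethoxy-2-methyl-5-(5-phenylpentyl)-5,6,7,8-tetrahydroquinolin-4(1H)-one | COc1c(C)n(OC)c2c(c1=O)[C@@H](CCCCCc1ccccc1)CC[C@H]2OC | target

## Count and risks

Total steps: 9. Longest linear sequence: 9 steps (1 to 17; 8 steps from 4).

Step 7 (ring closure, proposed new method). The pyridone carbon may be too weak a nucleophile, so the allyliridium could instead be captured by methoxide or revert; and the existing C8 centre may oppose the ligand, eroding the cis/trans selectivity. The fallback uses a known asymmetric Heck cyclisation to make the same C4a–C5 bond and sets out from 11. Iodination of the free pyridone carbon with N-iodosuccinimide (MeCN, rt, dark) should give 3-iodo-1,5-dimethoxy-2-[(1R)-1-methoxypent-4-en-1-yl]-6-methylpyridin-4(1H)-one F1. Cross-metathesis with allyltrimethylsilane (second-generation Grubbs catalyst RuCl2(=CHPh)(H2IMes)(PCy3), CH2Cl2, 40 °C) should give 3-iodo-1,5-dimethoxy-2-[(1R,4E)-1-methoxy-6-(trimethylsilyl)hex-4-en-1-yl]-6-methylpyridin-4(1H)-one F2. An allylsilane-terminated intramolecular Heck reaction (Pd2(dba)3·CHCl3, BINAP of the enantiomer that gives the cis isomer, Ag3PO4, DMF, 80 °C) then proceeds by 6-exo carbopalladation and β-silyl elimination to the vinyl compound, and the route is rejoined at 14.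

Step 5 (methyl relocation). Demethylation may occur mainly at the N–O methyl, so that the sequence stalls at the N-oxide, or the alkoxypyridinium–iodide pair may fragment at the N–O bond under light. The fallback separates the two events and sets out from 9. Nucleophilic O4-demethylation (NaSEt, DMF, 100 °C, then mild acid) should give 1-hydroxy-5-methoxy-2-[(1R)-1-methoxypent-4-en-1-yl]-6-methylpyridin-4(1H)-one F3. Methylation of its hydroxamate-type N–OH (MeI, K2CO3, acetone, rt) comes back to the route at 11; any O4-methylation only regenerates 9, which is recycled.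

Step 8 (chain extension by cross-metathesis). Turnover may be slow because the branched C5 position hinders the alkene and O4 can chelate the ruthenium carbene, and alkene migration into conjugation with the ring would erase C5. The fallback replaces metathesis by hydroboration and alkyl–alkyl Suzuki–Miyaura coupling and sets out from 14. Hydroboration with 9-BBN (THF, rt) should give (5S,8R)-5-[2-(9-borabicyclo[3.3.1]nonan-9-yl)ethyl]-1,3,8-trimethoxy-2-methyl-5,6,7,8-tetrahydroquinolin-4(1H)-one F4, used without isolation. Coupling with 1-bromo-3-phenylpropane (Pd(OAc)2, PCy3, K3PO4·H2O, THF, rt) gives the saturated chain directly and comes back to the route at 17, so step 9 is not needed.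

## Further compounds

F1 | step 7 | 3-iodo-1,5-dimethoxy-2-[(1R)-1-methoxypent-4-en-1-yl]-6-methylpyridin-4(1H)-one | COc1c(C)n(OC)c(c(I)c1=O)[C@H](OC)CCC=C
F2 | step 7 | 3-iodo-1,5-dimethoxy-2-[(1R,4E)-1-methoxy-6-(trimethylsilyl)hex-4-en-1-yl]-6-methylpyridin-4(1H)-one | COc1c(C)n(OC)c(c(I)c1=O)[C@H](OC)CC/C=C/C[Si](C)(C)C
F3 | step 5 | 1-hydroxy-5-methoxy-2-[(1R)-1-methoxypent-4-en-1-yl]-6-methylpyridin-4(1H)-one | COc1c(C)n(O)c(cc1=O)[C@H](OC)CCC=C
F4 | step 8 | (5S,8R)-5-[2-(9-borabicyclo[3.3.1]nonan-9-yl)ethyl]-1,3,8-trimethoxy-2-methyl-5,6,7,8-tetrahydroquinolin-4(1H)-one | COc1c(C)n(OC)c2c(c1=O)[C@@H](CCB1C3CCCC1CCC3)CC[C@H]2OC
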